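**Retrosynthetic overview**
1. Selaginellin 21 ⇐ tetra-O-TBS quinone methide 20 (fluoride). The cyclohexadienone ring A is made last by closing its C1(=O)–C2 bond: the acyl carbon of (2Z)-trienoate 18 attacks the terminal vinyl carbon.
2. 18 is released by base from δ-lactone 17. The lactone ring (an O–C bond to the triaryl carbon, absent from the target) is a temporary ring that fixes the Z geometry needed for closure and is cleaved in the same operation.
3. 17 ⇐ ring-closing enyne metathesis of but-3-enoate 16 ⇐ propargylic alcohol 13 ⇐ ketone 11 + ethynyl Grignard. Formally, the six carbons of ring A come from acetylene (2 C) and but-3-enoic acid (4 C).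
4. 11 ⇐ Suzuki (ring D), Sonogashira (ring E), lithiation between Br and Cl of ring C plus an aldehyde (ring B), from 2-bromo-4-chlorobenzaldehyde. Rings B–E are bought arenes; rings formed: lactone (step 9), then ring A (step 10).
5. Enabling feature: the exocyclic carbon on C4 of ring A bears two aryl rings (B and C). As an sp3 C–O centre it is a doubly benzylic, allylic leaving site; as the end of a 1,1-diaryl-1,3-diene it stabilises the cation formed on acylation. Ring A is locally C2-symmetric, so the geometry at C4=C is irrelevant.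

Key step: step 10

Assumption: the target SMILES has no stereodescriptor and the molecule has no stereocentre (the twisted ring C–C axis is exchanged by phenol/quinone-methide tautomerism), so no enantiocontrol is needed; intermediates with one stereocentre (6, 13, 15, 16, 17) are used as racemates.

Abbreviations: TBS = tert-butyldimethylsilyl; ArB = 4-(TBSO)phenyl; ArC = 4'-(TBSO)-4-(TBSOCH2)-3-{[4-(TBSO)phenyl]ethynyl}biphenyl-2-yl. Compounds 4, 8, 10, 12 and 14 are taken to be catalogue reagents.

Step 1
Reactants: 1 2-bromo-4-chlorobenzaldehyde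
Product: 2 (2-bromo-4-chlorophenyl)methanol
Conditions: NaBH4, MeOH, 0 °C
Reagents that add atoms: none
Why: Chemoselective borohydride reduction of the aldehyde; the aryl halides are not touched.

Step 2
Reactants: 2 (2-bromo-4-chlorophenyl)methanol
Product: 3 tert-butyl[(2-bromo-4-chlorobenzyl)oxy]dimethylsilane
Conditions: TBSCl, imidazole, DMF, rt
Reagents that add atoms: tert-butyldimethylsilyl chloride, CC(C)(C)[Si](C)(C)Cl
Why: Standard silylation of a primary alcohol; the ether should survive amide bases, organometallics, Pd and Ru catalysis.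

Step 3
Reactants: 3 tert-butyl[(2-bromo-4-chlorobenzyl)oxy]dimethylsilane; 4 4-[(tert-butyldimethylsilyl)oxy]benzaldehyde
Product: 6 rac-[2-bromo-6-chloro-3-(TBSOCH2)phenyl](ArB)methanol, via aryllithium 5 (not isolated)
Conditions: LDA (1.1 equiv), THF, −78 °C, 1 h; then 4, −78 °C; H2O quench at −78 °C
Reagents that add atoms: none
Why: Directed ortho-metalation: the C–H flanked by Br and Cl is the most acidic, LDA does not exchange the bromide, and the 2,6-dihaloaryllithium should be stable at −78 °C and add to the aldehyde; the carbinol centre is racemic and is oxidised in step 4.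

Step 4
Reactants: 6 rac-[2-bromo-6-chloro-3-(TBSOCH2)phenyl](ArB)methanol
Product: 7 [2-bromo-6-chloro-3-(TBSOCH2)phenyl](ArB)methanone
Conditions: Dess–Martin periodinane, CH2Cl2, rt
Reagents that add atoms: none
Why: Dess–Martin oxidation of a hindered diaryl carbinol; silyl ethers and aryl halides are inert.

Step 5
Reactants: 7 [2-bromo-6-chloro-3-(TBSOCH2)phenyl](ArB)methanone; 8 tert-butyl(4-ethynylphenoxy)dimethylsilane
Product: 9 [6-chloro-3-(TBSOCH2)-2-{[4-(TBSO)phenyl]ethynyl}phenyl](ArB)methanone
Conditions: PdCl2(PPh3)2 (5 mol%), CuI (5 mol%), Et3N/THF, 65 °C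
Reagents that add atoms: none
Why: Sonogashira coupling; the C–Br bond (activated by the ortho carbonyl) should react while the C–Cl bond stays intact with PPh3 ligands.

Step 6
Reactants: 9 [6-chloro-3-(TBSOCH2)-2-{[4-(TBSO)phenyl]ethynyl}phenyl](ArB)methanone; 10 {4-[(tert-butyldimethylsilyl)oxy]phenyl}boronic acid
Product: 11 (ArC)(ArB)methanone
Conditions: Pd(OAc)2 (5 mol%), SPhos (10 mol%), K3PO4 (3 equiv), toluene/H2O 20:1, 90 °C
Reagents that add atoms: none
Why: Suzuki–Miyaura coupling of an ortho-acyl-activated aryl chloride with a dialkylbiarylphosphine ligand; the low-water conditions are chosen to keep the aryl silyl ethers.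

Step 7
Reactants: 11 (ArC)(ArB)methanone; 12 ethynylmagnesium bromide
Product: 13 rac-1-(ArC)-1-(ArB)prop-2-yn-1-ol
Conditions: 12 (3 equiv), LaCl3·2LiCl (1 equiv), THF, 0 °C → rt; H2O
Reagents that add atoms: none
Why: 1,2-Addition of the slimmest carbon nucleophile to a non-enolisable, hindered diaryl ketone, promoted by the lanthanum salt; the racemic carbinol centre is erased in step 10.

Step 8
Reactants: 13 rac-1-(ArC)-1-(ArB)prop-2-yn-1-ol; 14 but-3-enoyl chloride
Product: 16 rac-1-(ArB)-1-(ArC)prop-2-yn-1-yl but-3-enoate, via lithium alkoxide 15 (not isolated)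
Conditions: LiHMDS (1.0 equiv), THF, −78 °C; then 14 (1.3 equiv), −78 → −20 °C; pH 7 buffer
Reagents that add atoms: none
Why: O-Acylation of the pre-formed lithium alkoxide (O–H is far more acidic than the alkyne C–H); the cold, amine-free conditions are meant to keep the β,γ-unsaturated acyl group out of conjugation.

Step 9
Reactants: 16 rac-1-(ArB)-1-(ArC)prop-2-yn-1-yl but-3-enoate
Product: 17 rac-6-(ArB)-6-(ArC)-5-ethenyl-3,6-dihydro-2H-pyran-2-one
Conditions: Grubbs II (10 mol%), ethylene (1 atm), toluene, 70 °C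
Reagents that add atoms: none
Why: Ring-closing enyne metathesis of a 1,7-enyne in the exo mode under ethylene should give the six-membered lactone with a 1-vinyl diene; the hindered internal diarylalkyne should not compete with the terminal alkyne.

Step 10
Reactants: 17 rac-6-(ArB)-6-(ArC)-5-ethenyl-3,6-dihydro-2H-pyran-2-one
Product: 20 4-[(ArB)(ArC)methylidene]cyclohexa-2,5-dien-1-one (tetra-O-TBS-selaginellin), via potassium (2Z)-trienoate 18 (not isolated), via mixed trifluoroacetic anhydride 19 (not isolated)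
Conditions: KHMDS (1.05 equiv), THF, −78 → −20 °C; then 2,6-di-tert-butyl-4-methylpyridine (1.5 equiv), (CF3CO)2O (1.05 equiv), CH2Cl2, −78 → 0 °C; aq NaHCO3
Reagents that add atoms: none
Why: Proposed new method: KHMDS removes a C3–H of lactone 17 (α to C=O and allylic) and the resulting 2-oxido-2H-pyran opens by retro-oxa-6π electrocyclisation (a vinylogous E1cB) with cleavage of the doubly benzylic C6–O bond, giving carboxylate 18 whose C2=C3 bond is Z because both carbons were ring members; O-trifluoroacetylation gives 19, whose acyl carbon attacks the CH2 terminus of the 1,1-diaryl-1,3-diene, and loss of the α-proton from the diarylallyl cation (a C-protonated quinone methide) gives the cyclohexa-2,5-dienone. The closest known reaction types are the base-induced opening of 5,6-dihydro-2H-pyran-2-ones to (2Z)-dienoic acids and the TFAA-mediated intramolecular Darzens–Nenitzescu/Friedel–Crafts acylation of alkenes; their union to build a fuchsone ring is what is new. Ring A is the only ring closed, in a 6-endo-trig cation–olefin mode through the bond between the carbonyl carbon C1 and the α-carbon C2 (the former vinyl CH2). No stereocentre is created and the one in 17 is erased; the geometry of the new exocyclic C4=C bond is irrelevant because ring A is locally C2-symmetric. The step needs Z geometry (secured by the lactone ring), attack at the diene terminus rather than at an aryl ortho position (secured by the six-membered transition state and the cation-stabilising aryl groups on the exocyclic carbon) and activation of the carboxylate before the diene meets the anhydride (secured by the anionic carboxylate being the best nucleophile at −78 °C with 1.05 equiv of anhydride).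

Step 11
Reactants: 20 4-[(ArB)(ArC)methylidene]cyclohexa-2,5-dien-1-one (tetra-O-TBS-selaginellin)
Product: 21 selaginellin
Conditions: TBAF (6 equiv), AcOH (6 equiv), THF, 0 °C → rt
Reagents that add atoms: none
Why: Fluoride cleavage of three aryl and one alkyl TBS ether; the acetic acid buffer is meant to suppress alkoxide cyclisation onto the ortho alkyne, and the fuchsone-type quinone methide should survive.

**Compound list**
1 | 2-bromo-4-chlorobenzaldehyde | O=Cc1ccc(Cl)cc1Br | starting material
2 | (2-bromo-4-chlorophenyl)methanol | OCc1ccc(Cl)cc1Br | intermediate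
3 | tert-butyl[(2-bromo-4-chlorobenzyl)oxy]dimethylsilane | CC(C)(C)[Si](C)(C)OCc1ccc(Cl)cc1Br | intermediate
4 | 4-[(tert-butyldimethylsilyl)oxy]benzaldehyde | CC(C)(C)[Si](C)(C)Oc1ccc(C=O)cc1 | starting material
5 | 2-bromo-6-chloro-3-(TBSOCH2)phenyllithium (not isolated) | [Li]c1c(Cl)ccc(CO[Si](C)(C)C(C)(C)C)c1Br | intermediate
6 | rac-[2-bromo-6-chloro-3-(TBSOCH2)phenyl](ArB)methanol | OC(c1ccc(O[Si](C)(C)C(C)(C)C)cc1)c1c(Cl)ccc(CO[Si](C)(C)C(C)(C)C)c1Br | intermediate
7 | [2-bromo-6-chloro-3-(TBSOCH2)phenyl](ArB)methanone | O=C(c1ccc(O[Si](C)(C)C(C)(C)C)cc1)c1c(Cl)ccc(CO[Si](C)(C)C(C)(C)C)c1Br | intermediate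
8 | tert-butyl(4-ethynylphenoxy)dimethylsilane | C#Cc1ccc(O[Si](C)(C)C(C)(C)C)cc1 | starting material
9 | [6-chloro-3-(TBSOCH2)-2-{[4-(TBSO)phenyl]ethynyl}phenyl](ArB)methanone | O=C(c1ccc(O[Si](C)(C)C(C)(C)C)cc1)c1c(Cl)ccc(CO[Si](C)(C)C(C)(C)C)c1C#Cc1ccc(O[Si](C)(C)C(C)(C)C)cc1 | intermediate
10 | {4-[(tert-butyldimethylsilyl)oxy]phenyl}boronic acid | OB(O)c1ccc(O[Si](C)(C)C(C)(C)C)cc1 | starting material
11 | (ArC)(ArB)methanone | O=C(c1ccc(O[Si](C)(C)C(C)(C)C)cc1)c1c(-c2ccc(O[Si](C)(C)C(C)(C)C)cc2)ccc(CO[Si](C)(C)C(C)(C)C)c1C#Cc1ccc(O[Si](C)(C)C(C)(C)C)cc1 | intermediate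
12 | ethynylmagnesium bromide | C#C[Mg]Br | starting material
13 | rac-1-(ArC)-1-(ArB)prop-2-yn-1-ol | C#CC(O)(c1ccc(O[Si](C)(C)C(C)(C)C)cc1)c1c(-c2ccc(O[Si](C)(C)C(C)(C)C)cc2)ccc(CO[Si](C)(C)C(C)(C)C)c1C#Cc1ccc(O[Si](C)(C)C(C)(C)C)cc1 | intermediate
14 | but-3-enoyl chloride | C=CCC(Cl)=O | starting material
15 | lithium alkoxide of 13 (racemic, not isolated) | C#CC(O[Li])(c1ccc(O[Si](C)(C)C(C)(C)C)cc1)c1c(-c2ccc(O[Si](C)(C)C(C)(C)C)cc2)ccc(CO[Si](C)(C)C(C)(C)C)c1C#Cc1ccc(O[Si](C)(C)C(C)(C)C)cc1 | intermediate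
16 | rac-1-(ArB)-1-(ArC)prop-2-yn-1-yl but-3-enoate | C=CCC(=O)OC(C#C)(c1ccc(O[Si](C)(C)C(C)(C)C)cc1)c1c(-c2ccc(O[Si](C)(C)C(C)(C)C)cc2)ccc(CO[Si](C)(C)C(C)(C)C)c1C#Cc1ccc(O[Si](C)(C)C(C)(C)C)cc1 | intermediate
17 | rac-6-(ArB)-6-(ArC)-5-ethenyl-3,6-dihydro-2H-pyran-2-one | O=C1CC=C(C=C)C(O1)(c1ccc(O[Si](C)(C)C(C)(C)C)cc1)c1c(-c2ccc(O[Si](C)(C)C(C)(C)C)cc2)ccc(CO[Si](C)(C)C(C)(C)C)c1C#Cc1ccc(O[Si](C)(C)C(C)(C)C)cc1 | intermediate
18 | potassium (2Z)-4-[(ArB)(ArC)methylidene]hexa-2,5-dienoate (tetrasubstituted C=C geometry not defined, both converge; not isolated) | [K+].[O-]C(=O)/C=C\C(C=C)=C(c1ccc(O[Si](C)(C)C(C)(C)C)cc1)c1c(-c2ccc(O[Si](C)(C)C(C)(C)C)cc2)ccc(CO[Si](C)(C)C(C)(C)C)c1C#Cc1ccc(O[Si](C)(C)C(C)(C)C)cc1 | intermediate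
19 | (2Z)-4-[(ArB)(ArC)methylidene]hexa-2,5-dienoic trifluoroacetic anhydride (not isolated) | O=C(OC(=O)C(F)(F)F)/C=C\C(C=C)=C(c1ccc(O[Si](C)(C)C(C)(C)C)cc1)c1c(-c2ccc(O[Si](C)(C)C(C)(C)C)cc2)ccc(CO[Si](C)(C)C(C)(C)C)c1C#Cc1ccc(O[Si](C)(C)C(C)(C)C)cc1 | intermediate
20 | 4-[(ArB)(ArC)methylidene]cyclohexa-2,5-dien-1-one (tetra-O-TBS-selaginellin) | O=C1C=CC(=C(c2ccc(O[Si](C)(C)C(C)(C)C)cc2)c2c(-c3ccc(O[Si](C)(C)C(C)(C)C)cc3)ccc(CO[Si](C)(C)C(C)(C)C)c2C#Cc2ccc(O[Si](C)(C)C(C)(C)C)cc2)C=C1 | intermediate
21 | selaginellin | O=C1C=CC(=C(c2ccc(O)cc2)c2c(-c3ccc(O)cc3)ccc(CO)c2C#Cc2ccc(O)cc2)C=C1 | target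

**Step count and risks**
Total step count: 11. Longest linear sequence: 11 steps (1 → 21); all coupling partners are purchased.

Steps most likely to fail:

1. Step 10 (proposed new method). Possible failures are Z → E isomerisation of the activated trienoate before closure, intermolecular C-trifluoroacetylation or polymerisation of the electron-rich dendralene-type triene, and acid-induced re-lactonisation or loss of silyl groups. Fallback with known chemistry, in which ring A comes from a bought arene: starting from ketone 11, (4-bromophenoxy)(tert-butyl)dimethylsilane is lithiated with n-BuLi (THF, −78 °C) to give [4-(tert-butyldimethylsilyloxy)phenyl]lithium F1, which should add to 11 to give the penta-TBS triarylcarbinol F2. TBAF then AcOH should desilylate to the pentahydroxy triarylcarbinol F3, which should lose water to the quinone methide; the route is rejoined at 21.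

2. Step 8. Possible failures are slow acylation of the very hindered tertiary alkoxide, base-induced migration of the double bond into conjugation (a crotonate is dead for metathesis), retro-alkynylation, and alkoxide attack on the ortho alkyne. Fallback by ketene acylation instead of acyl substitution: starting from alcohol 13, crotonyl chloride is added slowly to 13 with Et3N and catalytic DMAP (toluene, 0 °C) so that buta-1,3-dien-1-one (vinylketene) F4 forms in the flask. The alcohol adds to its unhindered sp carbon, and kinetic α-protonation of the dienol should give the deconjugated ester; the route is rejoined at 16.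

3. Step 9. Possible failures are sequestration of the ruthenium alkylidene by chelation to the ester carbonyl, double-bond migration by Ru–H species, competing reaction of the internal diarylalkyne, and oligomerisation. Fallback that splits the enyne metathesis in two: starting from alcohol 13, ethylene–alkyne cross-metathesis (Grubbs II, ethylene, CH2Cl2, rt) should give the 2-substituted butadiene carbinol rac-2-methylidene-1-(ArB)-1-(ArC)but-3-en-1-ol F5. Acylation as in step 8 should give its but-3-enoate F6, and olefin ring-closing metathesis onto the 1,1-disubstituted alkene (Hoveyda–Grubbs II, CH2Cl2, 40 °C) should give the lactone; the route is rejoined at 17.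

**Further compounds**
F1 | step 10 | [4-(tert-butyldimethylsilyloxy)phenyl]lithium | [Li]c1ccc(O[Si](C)(C)C(C)(C)C)cc1
F2 | step 10 | bis(ArB)(ArC)methanol (penta-TBS triarylcarbinol) | OC(c1ccc(O[Si](C)(C)C(C)(C)C)cc1)(c1ccc(O[Si](C)(C)C(C)(C)C)cc1)c1c(-c2ccc(O[Si](C)(C)C(C)(C)C)cc2)ccc(CO[Si](C)(C)C(C)(C)C)c1C#Cc1ccc(O[Si](C)(C)C(C)(C)C)cc1
F3 | step 10 | pentahydroxy triarylcarbinol (hydrate of selaginellin) | OC(c1ccc(O)cc1)(c1ccc(O)cc1)c1c(-c2ccc(O)cc2)ccc(CO)c1C#Cc1ccc(O)cc1
F4 | step 8 | buta-1,3-dien-1-one (vinylketene) | C=CC=C=O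
F5 | step 9 | rac-2-methylidene-1-(ArB)-1-(ArC)but-3-en-1-ol | C=CC(=C)C(O)(c1ccc(O[Si](C)(C)C(C)(C)C)cc1)c1c(-c2ccc(O[Si](C)(C)C(C)(C)C)cc2)ccc(CO[Si](C)(C)C(C)(C)C)c1C#Cc1ccc(O[Si](C)(C)C(C)(C)C)cc1
F6 | step 9 | rac-2-methylidene-1-(ArB)-1-(ArC)but-3-en-1-yl but-3-enoate | C=CCC(=O)OC(C(=C)C=C)(c1ccc(O[Si](C)(C)C(C)(C)C)cc1)c1c(-c2ccc(O[Si](C)(C)C(C)(C)C)cc2)ccc(CO[Si](C)(C)C(C)(C)C)c1C#Cc1ccc(O[Si](C)(C)C(C)(C)C)cc1
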